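Retrosynthesis: the eight phenolic O–H bonds go back to methyl ethers; the two aryl–C(=O) bonds of the 2,6-dihydroxybenzoyl ends are cut to a dialdehyde and 2,6-dimethoxyphenyllithium; the biaryl C–C bond and the adjacent C4–O bond of ring A are cut together to a 3-methoxyaryne, an aryl Grignard reagent and an oxygen electrophile; each chain is cut between its first and second carbon (Wittig) to a benzaldehyde and one common C8 phosphonium salt.
Enabling feature: ring A (chain at C1) carries O at C3, O at C4 and the aryl group at C5 in an unbroken row, so C4 and C5 are the two aryne carbons and the C3 methoxy group beside them decides which one receives carbon; ring B is joined at the carbon para to an oxygen and ortho to its chain, which is where a 4-alkylveratrole takes up bromine.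
Forward order: no ring is built; the C9 chains are attached to the two benzaldehydes, the two arenes are joined in the aryne step, both chain ends are then elaborated in parallel to the aryl ketones, and the eight methyl ethers are removed last.
Stereochemistry: none to set; the target has no stereocentre and no alkene, and the biaryl axis, with one ortho substituent on each ring, is not configurationally stable.

Key step: step 10

Remark on the chemistry: the two Wittig alkenes are drawn as the Z isomers expected to predominate (either isomer gives the same alkane on hydrogenation), and the bis-carbinol of the end-game is a stereoisomer mixture that the following oxidation erases.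

Step 1
Reactants: 1 8-bromooctan-1-ol
Product: 2 (8-hydroxyoctyl)triphenylphosphonium bromide
Conditions: PPh3, MeCN, reflux
Reagents that add atoms: triphenylphosphine, c1ccc(cc1)P(c1ccccc1)c1ccccc1
Why: quaternisation of triphenylphosphine by a primary alkyl bromide (SN2) is reliable and the free hydroxyl group does not interfere.

Step 2
Reactants: 2 (8-hydroxyoctyl)triphenylphosphonium bromide; 3 3,4-dimethoxybenzaldehyde
Product: 4 (Z)-9-(3,4-dimethoxyphenyl)non-8-en-1-ol
Conditions: 2, NaN(SiMe3)2 (2 equiv per 2), THF, 0 °C; then 3, −78 °C to rt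
Reagents that add atoms: none
Why: Wittig olefination with a non-stabilised ylide, in which the first equivalent of base takes the hydroxyl proton and the second forms the ylide; the alkene geometry is irrelevant because the double bond is hydrogenated next.

Step 3
Reactants: 4 (Z)-9-(3,4-dimethoxyphenyl)non-8-en-1-ol
Product: 5 9-(3,4-dimethoxyphenyl)nonan-1-ol
Conditions: H2 (1 atm), 10% Pd/C, EtOAc, rt
Reagents that add atoms: none
Why: heterogeneous catalytic hydrogenation saturates the styrene-type alkene and leaves the aryl ethers and the primary alcohol untouched.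

Step 4
Reactants: 5 9-(3,4-dimethoxyphenyl)nonan-1-ol
Product: 6 9-(2-bromo-4,5-dimethoxyphenyl)nonan-1-ol
Conditions: NBS, MeCN, 0 °C to rt
Reagents that add atoms: N-bromosuccinimide, O=C1CCC(=O)N1Br
Why: electrophilic aromatic bromination of a 4-alkylveratrole occurs at the ring position para to one methoxy group and ortho to the chain, and under these ionic conditions neither the benzylic position nor the alcohol reacts.

Step 5
Reactants: 6 9-(2-bromo-4,5-dimethoxyphenyl)nonan-1-ol
Product: 7 [9-(2-bromo-4,5-dimethoxyphenyl)nonyloxy](tert-butyl)dimethylsilane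
Conditions: TBSCl, imidazole, DMF, rt
Reagents that add atoms: tert-butyldimethylsilyl chloride, CC(C)(C)[Si](C)(C)Cl
Why: standard silylation of a primary alcohol removes the only acidic proton before the organometallic steps; it is placed after the bromination so that the silyl ether never meets traces of HBr.

Step 6
Reactants: 2 (8-hydroxyoctyl)triphenylphosphonium bromide; 8 3-fluoro-5-methoxybenzaldehyde
Product: 9 (Z)-9-(3-fluoro-5-methoxyphenyl)non-8-en-1-ol
Conditions: 2, NaN(SiMe3)2 (2 equiv per 2), THF, 0 °C; then 8, −78 °C to rt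
Reagents that add atoms: none
Why: the same Wittig olefination as in step 2, and the aryl fluoride is inert to the ylide at these temperatures.

Step 7
Reactants: 9 (Z)-9-(3-fluoro-5-methoxyphenyl)non-8-en-1-ol
Product: 10 9-(3-fluoro-5-methoxyphenyl)nonan-1-ol
Conditions: H2 (1 atm), 10% Pd/C, EtOAc, rt
Reagents that add atoms: none
Why: catalytic hydrogenation of the alkene proceeds at atmospheric pressure, under which the aryl C–F bond is not cleaved.

Step 8
Reactants: 10 9-(3-fluoro-5-methoxyphenyl)nonan-1-ol
Product: 11 tert-butyl[9-(3-fluoro-5-methoxyphenyl)nonyloxy]dimethylsilane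
Conditions: TBSCl, imidazole, DMF, rt
Reagents that add atoms: tert-butyldimethylsilyl chloride, CC(C)(C)[Si](C)(C)Cl
Why: silylation of the primary alcohol as in step 5 gives an aryne precursor that has no proton more acidic than the ring C–H between fluorine and methoxy.

Step 9
Reactants: 7 [9-(2-bromo-4,5-dimethoxyphenyl)nonyloxy](tert-butyl)dimethylsilane
Product: 12 {2-[9-(tert-butyldimethylsilyloxy)nonyl]-4,5-dimethoxyphenyl}magnesium bromide (THF solution, titrated and used at once)
Conditions: Mg turnings (I2 crystal), THF, 50–65 °C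
Reagents that add atoms: magnesium, [Mg]
Why: Grignard formation by insertion of magnesium into the aryl C–Br bond is compatible with the methyl ethers and the silyl ether.

Step 10
Reactants: 11 tert-butyl[9-(3-fluoro-5-methoxyphenyl)nonyloxy]dimethylsilane; 12 {2-[9-(tert-butyldimethylsilyloxy)nonyl]-4,5-dimethoxyphenyl}magnesium bromide
Product: 17 2',5-bis[9-(tert-butyldimethylsilyloxy)nonyl]-3,4',5'-trimethoxybiphenyl-2-ol, via ring A aryllithium 13 (not isolated), via 3-methoxyaryne 14 (not isolated), via biarylmagnesium bromide 15 (not isolated), via biaryl dimethyl boronate 16 (not isolated)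
Conditions: 11, n-BuLi (1.0 equiv), THF, −78 °C; 12 (1.5 equiv) added at −78 °C, then warm slowly to rt; B(OMe)3, 0 °C to rt; 30% H2O2, aq NaOH, 0 °C
Reagents that add atoms: hydrogen peroxide, OO
Why: n-BuLi removes the one ring proton of 11 that lies between fluorine and methoxy (directed ortho-metalation at the most acidic site) to give 13, which loses LiF on warming and so releases the 3-methoxyaryne 14 only in the presence of excess 12. Carbomagnesiation of the aryne by 12 forms the biaryl C–C bond at the carbon that carried fluorine and places magnesium on the neighbouring carbon (15); B(OMe)3 captures this anion as boronate 16, and alkaline H2O2 triggers the 1,2-shift of the aryl group from boron to oxygen that gives phenol 17. The closest known reaction type is the one-pot addition of an aryl Grignard reagent to an aryne made from an ortho-lithiated fluoroarene with electrophilic quench of the resulting 2-biaryl magnesium species, joined to the standard borate/peroxide hydroxylation of aryl Grignard reagents. No ring closes and no stereocentre arises. The selectivity needed is regioselective addition to an unsymmetrical aryne: the methoxy group on the carbon next to the triple bond polarises and distorts it so that the nucleophile enters at the remote terminus and the charge develops at the inductively stabilised carbon beside oxygen, while the site of metalation is fixed by the two flanking heteroatoms. Addition of 13 to its own aryne is held back by the excess of 12 and by letting the aryne form slowly as the mixture warms.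

Step 11
Reactants: 17 2',5-bis[9-(tert-butyldimethylsilyloxy)nonyl]-3,4',5'-trimethoxybiphenyl-2-ol
Product: 18 2',5-bis[9-(tert-butyldimethylsilyloxy)nonyl]-2,3,4',5'-tetramethoxybiphenyl
Conditions: MeI, K2CO3, DMF, rt
Reagents that add atoms: iodomethane, CI
Why: Williamson O-methylation of the phenoxide with the small electrophile MeI should proceed even at this flanked position, and the silyl ethers are stable to carbonate.

Step 12
Reactants: 18 2',5-bis[9-(tert-butyldimethylsilyloxy)nonyl]-2,3,4',5'-tetramethoxybiphenyl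
Product: 19 9,9'-(2,3,4',5'-tetramethoxybiphenyl-5,2'-diyl)bis(nonan-1-ol)
Conditions: camphor-10-sulfonic acid (cat.), MeOH/CH2Cl2 1:1, rt
Reagents that add atoms: none
Why: acid-catalysed methanolysis cleaves primary tert-butyldimethylsilyl ethers by transferring silicon to methanol, and aryl methyl ethers are inert to it.

Step 13
Reactants: 19 9,9'-(2,3,4',5'-tetramethoxybiphenyl-5,2'-diyl)bis(nonan-1-ol)
Product: 20 9,9'-(2,3,4',5'-tetramethoxybiphenyl-5,2'-diyl)dinonanal
Conditions: Dess–Martin periodinane, NaHCO3, CH2Cl2, 0 °C to rt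
Reagents that add atoms: none
Why: Dess–Martin oxidation takes both primary alcohols to aldehydes without over-oxidation and without touching the electron-rich arenes, the bicarbonate buffering the acetic acid released.

Step 14
Reactants: 20 9,9'-(2,3,4',5'-tetramethoxybiphenyl-5,2'-diyl)dinonanal; 21 1,3-dimethoxybenzene
Product: 23 9,9'-(2,3,4',5'-tetramethoxybiphenyl-5,2'-diyl)bis[1-(2,6-dimethoxyphenyl)nonan-1-ol] (stereoisomer mixture), via 2,6-dimethoxyphenyllithium 22 (not isolated)
Conditions: 21 (3.3 equiv), n-BuLi (3.0 equiv), THF, 0 °C to rt; then 20, −78 to 0 °C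
Reagents that add atoms: none
Why: directed ortho-lithiation of 1,3-dimethoxybenzene occurs at C2 between the two methoxy groups, and the aryllithium adds 1,2 to both aldehydes at low temperature; the two carbinol centres form without control and are removed in the next step.

Step 15
Reactants: 23 9,9'-(2,3,4',5'-tetramethoxybiphenyl-5,2'-diyl)bis[1-(2,6-dimethoxyphenyl)nonan-1-ol]
Product: 24 9,9'-(2,3,4',5'-tetramethoxybiphenyl-5,2'-diyl)bis[1-(2,6-dimethoxyphenyl)nonan-1-one]
Conditions: Dess–Martin periodinane, NaHCO3, CH2Cl2, rt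
Reagents that add atoms: none
Why: Dess–Martin oxidation converts the hindered secondary benzylic alcohols into aryl ketones, and the buffer protects the electron-rich benzylic carbinols from acid-induced dehydration.

Step 16
Reactants: 24 9,9'-(2,3,4',5'-tetramethoxybiphenyl-5,2'-diyl)bis[1-(2,6-dimethoxyphenyl)nonan-1-one]
Product: 25 9,9'-(2,3,4',5'-tetrahydroxybiphenyl-5,2'-diyl)bis[1-(2,6-dihydroxyphenyl)nonan-1-one] (CNP0305015.0)
Conditions: BBr3 (excess), CH2Cl2, −78 °C to rt; then MeOH/H2O, 0 °C, under argon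
Reagents that add atoms: none
Why: BBr3 cleaves aryl methyl ethers by coordination to oxygen and bromide attack at the methyl group, the four ethers ortho to the ketones being assisted by chelation, and the aryl borates formed are hydrolysed to the octaphenol on work-up.

Compound list
1 | 8-bromooctan-1-ol | OCCCCCCCCBr | starting material
2 | (8-hydroxyoctyl)triphenylphosphonium bromide | OCCCCCCCC[P+](c1ccccc1)(c1ccccc1)c1ccccc1.[Br-] | intermediate
3 | 3,4-dimethoxybenzaldehyde | COc1ccc(C=O)cc1OC | starting material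
4 | (Z)-9-(3,4-dimethoxyphenyl)non-8-en-1-ol | COc1ccc(/C=C\CCCCCCCO)cc1OC | intermediate
5 | 9-(3,4-dimethoxyphenyl)nonan-1-ol | COc1ccc(CCCCCCCCCO)cc1OC | intermediate
6 | 9-(2-bromo-4,5-dimethoxyphenyl)nonan-1-ol | COc1cc(Br)c(CCCCCCCCCO)cc1OC | intermediate
7 | [9-(2-bromo-4,5-dimethoxyphenyl)nonyloxy](tert-butyl)dimethylsilane | COc1cc(Br)c(CCCCCCCCCO[Si](C)(C)C(C)(C)C)cc1OC | intermediate
8 | 3-fluoro-5-methoxybenzaldehyde | COc1cc(F)cc(C=O)c1 | starting material
9 | (Z)-9-(3-fluoro-5-methoxyphenyl)non-8-en-1-ol | COc1cc(F)cc(/C=C\CCCCCCCO)c1 | intermediate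
10 | 9-(3-fluoro-5-methoxyphenyl)nonan-1-ol | COc1cc(F)cc(CCCCCCCCCO)c1 | intermediate
11 | tert-butyl[9-(3-fluoro-5-methoxyphenyl)nonyloxy]dimethylsilane | COc1cc(F)cc(CCCCCCCCCO[Si](C)(C)C(C)(C)C)c1 | intermediate
12 | {2-[9-(tert-butyldimethylsilyloxy)nonyl]-4,5-dimethoxyphenyl}magnesium bromide | COc1cc([Mg]Br)c(CCCCCCCCCO[Si](C)(C)C(C)(C)C)cc1OC | intermediate
13 | 2-fluoro-6-methoxy-4-[9-(tert-butyldimethylsilyloxy)nonyl]phenyllithium | COc1c([Li])c(F)cc(CCCCCCCCCO[Si](C)(C)C(C)(C)C)c1 | intermediate
14 | 3-methoxy-5-[9-(tert-butyldimethylsilyloxy)nonyl]benzyne (1,2-didehydrobenzene, methoxy beside the triple bond) | COC1=CC(CCCCCCCCCO[Si](C)(C)C(C)(C)C)=CC#C1 | intermediate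
15 | {2',5-bis[9-(tert-butyldimethylsilyloxy)nonyl]-3,4',5'-trimethoxybiphenyl-2-yl}magnesium bromide | COc1cc(CCCCCCCCCO[Si](C)(C)C(C)(C)C)cc(-c2cc(OC)c(OC)cc2CCCCCCCCCO[Si](C)(C)C(C)(C)C)c1[Mg]Br | intermediate
16 | dimethyl {2',5-bis[9-(tert-butyldimethylsilyloxy)nonyl]-3,4',5'-trimethoxybiphenyl-2-yl}boronate | COc1cc(CCCCCCCCCO[Si](C)(C)C(C)(C)C)cc(-c2cc(OC)c(OC)cc2CCCCCCCCCO[Si](C)(C)C(C)(C)C)c1B(OC)OC | intermediate
17 | 2',5-bis[9-(tert-butyldimethylsilyloxy)nonyl]-3,4',5'-trimethoxybiphenyl-2-ol | COc1cc(CCCCCCCCCO[Si](C)(C)C(C)(C)C)cc(-c2cc(OC)c(OC)cc2CCCCCCCCCO[Si](C)(C)C(C)(C)C)c1O | intermediate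
18 | 2',5-bis[9-(tert-butyldimethylsilyloxy)nonyl]-2,3,4',5'-tetramethoxybiphenyl | COc1cc(CCCCCCCCCO[Si](C)(C)C(C)(C)C)cc(-c2cc(OC)c(OC)cc2CCCCCCCCCO[Si](C)(C)C(C)(C)C)c1OC | intermediate
19 | 9,9'-(2,3,4',5'-tetramethoxybiphenyl-5,2'-diyl)bis(nonan-1-ol) | COc1cc(CCCCCCCCCO)cc(-c2cc(OC)c(OC)cc2CCCCCCCCCO)c1OC | intermediate
20 | 9,9'-(2,3,4',5'-tetramethoxybiphenyl-5,2'-diyl)dinonanal | COc1cc(CCCCCCCCC=O)cc(-c2cc(OC)c(OC)cc2CCCCCCCCC=O)c1OC | intermediate
21 | 1,3-dimethoxybenzene | COc1cccc(OC)c1 | starting material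
22 | 2,6-dimethoxyphenyllithium | [Li]c1c(OC)cccc1OC | intermediate
23 | 9,9'-(2,3,4',5'-tetramethoxybiphenyl-5,2'-diyl)bis[1-(2,6-dimethoxyphenyl)nonan-1-ol], stereoisomer mixture | COc1cc(CCCCCCCCC(O)c2c(OC)cccc2OC)cc(-c2cc(OC)c(OC)cc2CCCCCCCCC(O)c2c(OC)cccc2OC)c1OC | intermediate
24 | 9,9'-(2,3,4',5'-tetramethoxybiphenyl-5,2'-diyl)bis[1-(2,6-dimethoxyphenyl)nonan-1-one] | COc1cc(CCCCCCCCC(=O)c2c(OC)cccc2OC)cc(-c2cc(OC)c(OC)cc2CCCCCCCCC(=O)c2c(OC)cccc2OC)c1OC | intermediate
25 | 9,9'-(2,3,4',5'-tetrahydroxybiphenyl-5,2'-diyl)bis[1-(2,6-dihydroxyphenyl)nonan-1-one], CNP0305015.0 | O=C(CCCCCCCCc1cc(O)c(O)c(-c2cc(O)c(O)cc2CCCCCCCCC(=O)c2c(O)cccc2O)c1)c1c(O)cccc1O | target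

Total step count: 16.
Longest linear sequence: 13 steps (steps 1, 2, 3, 4, 5, 9, 10, 11, 12, 13, 14, 15, 16, from 8-bromooctan-1-ol); the ring A branch (steps 6 to 8) joins at step 10.

Steps most likely to fail

Step 10. The lithiated fluoroarene may add to its own aryne faster than the ortho-substituted Grignard reagent does. The doubly flanked biaryl magnesium species may also be protonated rather than borylated, so that the biaryl forms poorly or without its oxygen. The fallback sets out from 12 and 2 and returns at 18, bypassing 17 and step 11; it makes the biaryl bond by Suzuki–Miyaura coupling with the ring A oxygen pattern already in place. Grignard reagent 12 is quenched with 2-isopropoxy-4,4,5,5-tetramethyl-1,3,2-dioxaborolane (THF, −78 °C to rt) to give 2-{2-[9-(tert-butyldimethylsilyloxy)nonyl]-4,5-dimethoxyphenyl}-4,4,5,5-tetramethyl-1,3,2-dioxaborolane F1. Commercial 3-bromo-4,5-dimethoxybenzaldehyde (COc1cc(C=O)cc(Br)c1OC) is olefinated with the ylide of 2 as in step 2 to give (Z)-9-(3-bromo-4,5-dimethoxyphenyl)non-8-en-1-ol F2. The alkene is saturated with H2 over RhCl(PPh3)3 in toluene/EtOH, which spares the aryl bromide, to give 9-(3-bromo-4,5-dimethoxyphenyl)nonan-1-ol F3. Silylation as in step 5 gives [9-(3-bromo-4,5-dimethoxyphenyl)nonyloxy](tert-butyl)dimethylsilane F4. Cross-coupling of F1 with F4 (Pd(OAc)2, SPhos, K3PO4, toluene/H2O, 90 °C) should then give 18.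

Step 14. The hindered, strongly basic aryllithium may deprotonate the enolisable aldehydes, so that aldol condensation and mono-addition compete with the twofold 1,2-addition. The fallback sets out from 20 and returns at 24, bypassing 23 and step 15; it replaces carbonyl addition by acylation. Pinnick oxidation of 20 (NaClO2, NaH2PO4, 2-methylbut-2-ene, t-BuOH/H2O) gives 9,9'-(2,3,4',5'-tetramethoxybiphenyl-5,2'-diyl)dinonanoic acid F5. Coupling with N,O-dimethylhydroxylamine hydrochloride (EDC·HCl, HOBt, i-Pr2NEt, CH2Cl2) gives 9,9'-(2,3,4',5'-tetramethoxybiphenyl-5,2'-diyl)bis(N-methoxy-N-methylnonanamide) F6. Addition of 22 (THF, −78 to 0 °C) should stop at the chelated tetrahedral intermediates and release diketone 24 on work-up.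

Step 16. Eight ether cleavages in one operation may stall at partly methylated stages, and the long exposure to excess BBr3 and HBr that full conversion needs may degrade the liberated catechols, which also oxidise in air during work-up. The fallback sets out from 20 and returns at 25; it carries the resorcinol oxygens as methoxymethyl ethers so that only the four catechol methyl ethers are left for the Lewis acid. Commercial 1,3-bis(methoxymethoxy)benzene (COCOc1cccc(OCOC)c1) is lithiated (n-BuLi, THF, 0 °C) to 2,6-bis(methoxymethoxy)phenyllithium F7. This is added to 20 as in step 14 to give 9,9'-(2,3,4',5'-tetramethoxybiphenyl-5,2'-diyl)bis{1-[2,6-bis(methoxymethoxy)phenyl]nonan-1-ol} F8. Buffered Dess–Martin oxidation as in step 15 gives 9,9'-(2,3,4',5'-tetramethoxybiphenyl-5,2'-diyl)bis{1-[2,6-bis(methoxymethoxy)phenyl]nonan-1-one} F9. HCl in MeOH at rt removes the four acetals to give 9,9'-(2,3,4',5'-tetramethoxybiphenyl-5,2'-diyl)bis[1-(2,6-dihydroxyphenyl)nonan-1-one] F10. BBr3 (CH2Cl2, −78 to 0 °C), now needed only for the two veratrole units, should give 25.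

Further compounds
F1 | step 10 | 2-{2-[9-(tert-butyldimethylsilyloxy)nonyl]-4,5-dimethoxyphenyl}-4,4,5,5-tetramethyl-1,3,2-dioxaborolane | COc1cc(B2OC(C)(C)C(C)(C)O2)c(CCCCCCCCCO[Si](C)(C)C(C)(C)C)cc1OC
F2 | step 10 | (Z)-9-(3-bromo-4,5-dimethoxyphenyl)non-8-en-1-ol | COc1cc(/C=C\CCCCCCCO)cc(Br)c1OC
F3 | step 10 | 9-(3-bromo-4,5-dimethoxyphenyl)nonan-1-ol | COc1cc(CCCCCCCCCO)cc(Br)c1OC
F4 | step 10 | [9-(3-bromo-4,5-dimethoxyphenyl)nonyloxy](tert-butyl)dimethylsilane | COc1cc(CCCCCCCCCO[Si](C)(C)C(C)(C)C)cc(Br)c1OC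
F5 | step 14 | 9,9'-(2,3,4',5'-tetramethoxybiphenyl-5,2'-diyl)dinonanoic acid | COc1cc(CCCCCCCCC(O)=O)cc(-c2cc(OC)c(OC)cc2CCCCCCCCC(O)=O)c1OC
F6 | step 14 | 9,9'-(2,3,4',5'-tetramethoxybiphenyl-5,2'-diyl)bis(N-methoxy-N-methylnonanamide) | COc1cc(CCCCCCCCC(=O)N(C)OC)cc(-c2cc(OC)c(OC)cc2CCCCCCCCC(=O)N(C)OC)c1OC
F7 | step 16 | 2,6-bis(methoxymethoxy)phenyllithium | [Li]c1c(OCOC)cccc1OCOC
F8 | step 16 | 9,9'-(2,3,4',5'-tetramethoxybiphenyl-5,2'-diyl)bis{1-[2,6-bis(methoxymethoxy)phenyl]nonan-1-ol}, stereoisomer mixture | COc1cc(CCCCCCCCC(O)c2c(OCOC)cccc2OCOC)cc(-c2cc(OC)c(OC)cc2CCCCCCCCC(O)c2c(OCOC)cccc2OCOC)c1OC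
F9 | step 16 | 9,9'-(2,3,4',5'-tetramethoxybiphenyl-5,2'-diyl)bis{1-[2,6-bis(methoxymethoxy)phenyl]nonan-1-one} | COc1cc(CCCCCCCCC(=O)c2c(OCOC)cccc2OCOC)cc(-c2cc(OC)c(OC)cc2CCCCCCCCC(=O)c2c(OCOC)cccc2OCOC)c1OC
F10 | step 16 | 9,9'-(2,3,4',5'-tetramethoxybiphenyl-5,2'-diyl)bis[1-(2,6-dihydroxyphenyl)nonan-1-one] | COc1cc(CCCCCCCCC(=O)c2c(O)cccc2O)cc(-c2cc(OC)c(OC)cc2CCCCCCCCC(=O)c2c(O)cccc2O)c1OC
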